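At early times Wednesday's flask runs fast: by 1.00 min it holds 27.6% product, yet from 5.00 min to 12.0 min it gains 1.3 percentage points. This is the flask asked about.

the same everywhere: substrate 0.050 M; free catalyst 1.2 mM

|  | partner | remark | time |
|---|---|---|---|
| Wednesday's | 0.060 M | the very flask that is asked about, followed so far |  |
| flask | 0.0600 M |  | 15 min |

Wednesday's run (percent of the substrate charged)

| time / min | product / % |
|---|---|
| 1.00 | 27.6 |
| 2.00 | 35.8 |
| 5.00 | 41.3 |
| 12.0 | 42.6 |

(scatter of a reading: 0.3 percentage points)

- red: at 15 min take out 90% of the product then present, then wait 30 min
- violet: change nothing and wait 30 min more
- grey: at 15 min add partner, 50.0% of the amount charged, then wait 30 min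
- teal: at 15 min add free catalyst, 100% of the amount charged, then wait 30 min

- removed product is counted in
- additions bring no volume worth counting

1. product, in percent of the substrate first charged, at 15 min
2. which option adds most product ("none" when 2 percentage points or less is all one gets) (red / violet / grey / teal / none)
3. product present, with what was taken out counted in, in percent of the substrate first charged, after red
4. product present, with what was taken out counted in, in percent of the substrate first charged, after violet

I bracket the product at 15 min. From below, I take the last reading, 42.6%, since the product has grown at every reading. From above, I suppose the rate goes on falling, so the remaining minutes run at most at the average rate of the last interval: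

upper bound = 42.6% + 1.3 points × 3.00 min / 7.00 min = 43.2%

To tighten it I define the working life of the flask: the time in which its rate of making product falls by a factor e, as for a first-order decay. The gain from 2.00 min to 5.00 min is 5.5 points. The average rates of the two intervals differ by a factor 9.87, and their midpoints stand 5.00 min apart, so:

working life = 5.00 min / ln(9.87) = 2.18 min

The rate at 12.0 min times this life gives the tail still to come:

tail = 0.082 points

So my bracket closes to 42.6% to 42.7%, read with a scatter of 0.3 points.

The forecast says 42.7%, with a range of 42.2% to 43.2% that holds my whole bracket. It gives 42.8% after red and 42.8% after violet, and it chooses teal: “A fresh catalyst charge should restart the reaction”.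

The flask gives 42.6%, with 42.6% after red, 42.6% after violet, and teal as the best option.

    substrate + partner + free catalyst → product + free catalyst, rate k1*[substrate]*[partner]*[free catalyst]/(1 + ([substrate]/sat1)) (0.110 M, k = 190 M⁻² s⁻¹)
    partner + free catalyst → spent catalyst (k = 0.200 M⁻¹ s⁻¹)
    2 substrate → homo dimer (k = 0.0940 M⁻¹ s⁻¹)

The wait of 30 min is 13.8 working lives, and violet adds 0.007 points, while teal adds 5.2 points. Part of what gives teal its gain is the turning of partner + free catalyst into spent catalyst: in the same flask without that step, teal adds 0.12 points against 5.2 points. The neighbour flask with 0.020 M of substrate, at the same partner and catalyst charges, stands at 15 min with 55.7% product and 0.0159% free catalyst; counted on that free catalyst, its working life is 1.72 min, shorter than the 2.18 min read from the flask.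

(The runs were generated by integration from invented constants, and the scatter is random.)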